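**Strategy.** Atoms are numbered as in 4aH-chromen-5-one (O1, C2–C4, C4a, C5–C8, C8a). The pyran ring is a cis-allyl vinyl ether joining the quaternary carbon C4a to the enol-ether carbon C8a of a dearomatised acylphloroglucinol. Cutting O1–C8a and then C4a–C4 leads to flat, achiral deoxycohumulone, whose two prenyl-bearing ring carbons are homotopic, and a (Z)-iodoalkenol that already carries O1. In one operation a palladium-catalysed enantioselective dearomative C-alkenylation sets C4a and frees the C8a carbonyl as a vinylogous acid; the open hydroxyalkenyl dienone so formed then closes, the cis-held tertiary hydroxyl condensing onto C8a. The Z-alkene C3=C4 and the vinylogous ester C8=C8a–O1 are the features exploited.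

Key step: step 4

Assumption: the (R)-configured ligand is taken to deliver the (R)-configured quaternary carbon; if the sense of induction proves opposite, its enantiomer is used without other change.

**Step 1**
Reactants: 1 phloroglucinol (benzene-1,3,5-triol); 2 isobutyryl chloride (2-methylpropanoyl chloride)
Product: 3 phlorisobutyrophenone [2-methyl-1-(2,4,6-trihydroxyphenyl)propan-1-one]
Conditions: AlCl3 (3 equiv), PhNO2–CH2Cl2, 0 → 40 °C; aq. HCl
Reagents that add atoms: none
Why: Friedel–Crafts acylation of the very electron-rich triol should stop after one acyl group, because the chelated aryl ketone deactivates the ring.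

**Step 2**
Reactants: 3 phlorisobutyrophenone; 4 prenyl bromide (1-bromo-3-methylbut-2-ene, 2.1 equiv)
Product: 5 deoxycohumulone [2-methyl-1-[2,4,6-trihydroxy-3,5-bis(3-methylbut-2-en-1-yl)phenyl]propan-1-one]
Conditions: KOH (10 % aq.), 0 °C → rt
Reagents that add atoms: none
Why: C-alkylation of the ambident phloroglucinol anion in water, where solvation of oxygen disfavours O-alkylation, should prenylate both free ring carbons; mono- and triprenyl congeners are removed by chromatography.

**Step 3**
Reactants: 6 ethyl (Z)-3-iodoacrylate
Product: 7 (Z)-4-iodo-2-methylbut-3-en-2-ol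
Conditions: MeMgBr (2.3 equiv), THF, −78 → −20 °C; sat. aq. NH4Cl
Reagents that add atoms: methylmagnesium bromide, C[Mg]Br
Why: Double 1,2-addition of the Grignard reagent to the ester should give the tertiary alcohol with the Z-iodoalkene untouched, since at low temperature carbonyl addition outruns conjugate addition–elimination and iodine–magnesium exchange.

**Step 4**
Reactants: 5 deoxycohumulone; 7 (Z)-4-iodo-2-methylbut-3-en-2-ol (1.1 equiv)
Product: 9 (4aR)-7-hydroxy-2,2-dimethyl-4a,8-bis(3-methylbut-2-en-1-yl)-6-(2-methylpropanoyl)-2H-chromen-5(4aH)-one (CNP0119032.1), via hydroxyalkenyl dienone 8 (not isolated)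
Conditions: Pd2(dba)3 (2.5 mol %), (R)-2-(dicyclohexylphosphino)-2'-(dimethylamino)-1,1'-binaphthyl (6 mol %), K3PO4 (2 equiv), toluene, 70 °C; then aq. NaH2PO4 wash, crude 8 with PPTS (0.2 equiv), 4 Å MS, CH2Cl2, rt
Reagents that add atoms: none
Why: Proposed new method: zerovalent palladium inserts into the C–I bond of 7 with retention of the Z geometry, the potassium phenoxide of 5 (deprotonated at the unchelated 4-OH) binds the alkenyl complex of divalent palladium and, through its C-bound (oxa-allyl) form, undergoes C–C reductive elimination at a prenyl-bearing ring carbon to give dienone 8, the closest known reaction types being the palladium-catalysed enantioselective α-alkenylation of ketone enolates to quaternary carbons and the arylative dearomatisation of 1-substituted 2-naphthols with bulky monophosphines. The only new stereocentre, C4a (C6 of 8), is set in this reductive elimination by the axially chiral P,N-ligand (catalyst control), because C3 and C5 of 5 are homotopic and only the ring face has to be chosen. After acidification the tertiary hydroxyl O1, held next to the ring by the cis C3=C4 bond, adds to the C8a carbonyl carbon (6-exo-trig hemiketalisation) and loss of water gives the vinylogous ester, which closes the pyran ring through the O1–C8a bond. C- over O-alkenylation is needed and is secured by the soft, carbon-centred nucleophilicity of the phloroglucinol anion at its prenylated carbons (the same site that is alkylated on the way to colupulone) and by the reluctance of aryloxide–alkenyl C–O reductive elimination. Ring closure at C8a and not at C5 is needed and is secured because C5 is tied into the hydrogen-bonded β-triketone chelate with the isobutyryl group, whereas C8a is the free vinylogous-acid carbonyl and its enol ether keeps that chelate intact. PPTS is mild enough that the tertiary allylic alcohol should not ionise, so the ring oxygen is the former hydroxyl oxygen.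

**Compound list**
1 | phloroglucinol (benzene-1,3,5-triol) | Oc1cc(O)cc(O)c1 | starting material
2 | isobutyryl chloride (2-methylpropanoyl chloride) | CC(C)C(=O)Cl | starting material
3 | phlorisobutyrophenone, 2-methyl-1-(2,4,6-trihydroxyphenyl)propan-1-one | CC(C)C(=O)c1c(O)cc(O)cc1O | intermediate
4 | prenyl bromide (1-bromo-3-methylbut-2-ene) | CC(C)=CCBr | starting material
5 | deoxycohumulone, 2-methyl-1-[2,4,6-trihydroxy-3,5-bis(3-methylbut-2-en-1-yl)phenyl]propan-1-one | CC(C)C(=O)c1c(O)c(CC=C(C)C)c(O)c(CC=C(C)C)c1O | intermediate
6 | ethyl (Z)-3-iodoacrylate | CCOC(=O)/C=C\I | starting material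
7 | (Z)-4-iodo-2-methylbut-3-en-2-ol | CC(C)(O)/C=C\I | intermediate
8 | (6R)-3,5-dihydroxy-6-[(1Z)-3-hydroxy-3-methylbut-1-en-1-yl]-4,6-bis(3-methylbut-2-en-1-yl)-2-(2-methylpropanoyl)cyclohexa-2,4-dien-1-one | CC(C)=CCC1=C(O)[C@](/C=C\C(C)(C)O)(CC=C(C)C)C(=O)C(C(=O)C(C)C)=C1O | intermediate
9 | (4aR)-7-hydroxy-2,2-dimethyl-4a,8-bis(3-methylbut-2-en-1-yl)-6-(2-methylpropanoyl)-2H-chromen-5(4aH)-one (CNP0119032.1) | CC(C)=CCC1=C2OC(C)(C)C=C[C@@]2(CC=C(C)C)C(=O)C(C(=O)C(C)C)=C1O | target

**Step count.** Total steps: 4. Longest linear sequence: 3 (steps 1, 2 and 4; step 3 prepares the coupling partner).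

**Steps most likely to fail**

Step 4 (Proposed new method). The coupling may be diverted to C–O reductive elimination. Reductive elimination from the stabilised phenoxide may be so slow that the alkenyl iodide is reduced or dimerised. The ligand may discriminate the two ring faces poorly. Hemiketalisation may occur at C5 instead of C8a. The fallback uses known chemistry, sets out from 5 and comes back at 8. Electrophilic alkynylation of the stabilised enolate of 5 is carried out with the ethynylbenziodoxolone reagent 1-[3-methyl-3-(trimethylsilyloxy)but-1-yn-1-yl]-1,2-benziodoxol-3(1H)-one F1. F1 is prepared from commercial 2-methyl-4-(trimethylsilyl)but-3-yn-2-ol, 1-hydroxy-1,2-benziodoxol-3(1H)-one and TMSOTf, the excess of which silylates the hydroxyl. The alkynylation is run under phase-transfer conditions (K2CO3, toluene, a C2-symmetric binaphthyl-derived spiro ammonium bromide). It should give (6R)-3,5-dihydroxy-6-[3-methyl-3-(trimethylsilyloxy)but-1-yn-1-yl]-4,6-bis(3-methylbut-2-en-1-yl)-2-(2-methylpropanoyl)cyclohexa-2,4-dien-1-one F2, whose enantiomeric purity can be raised by crystallising its salt with 1-phenylethylamine (the enantiomer that delivers F2 in the crystals). Semihydrogenation over lead-poisoned Pd/CaCO3 with quinoline should then give the cis-alkene (6R)-3,5-dihydroxy-6-[(1Z)-3-methyl-3-(trimethylsilyloxy)but-1-en-1-yl]-4,6-bis(3-methylbut-2-en-1-yl)-2-(2-methylpropanoyl)cyclohexa-2,4-dien-1-one F3. PPTS in MeOH–CH2Cl2 removes the silyl group to give 8, which closes to 9 as in step 4.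

Step 2. Under- and over-alkylation (mono- and triprenyl products) and O-alkylation may erode the amount of the symmetric diprenyl compound. The fallback sets out from 3 and comes back at 5. It is a Friedel–Crafts prenylation under Lewis acid, with 2-methylbut-3-en-2-ol and BF3·OEt2 in dioxane at rt, in which the prenyl cation attacks the neutral phenol instead of an alkyl halide meeting the phenoxide. New compound on the way: none F0.

Step 3. Conjugate addition–elimination at the iodine-bearing carbon, iodine–magnesium exchange or Z-to-E isomerisation may compete with carbonyl addition. The fallback bypasses 6: it sets out from commercial 2-methylbut-3-yn-2-ol rather than from a numbered compound and comes back at 7. Iodination of the terminal alkyne (N-iodosuccinimide, AgNO3 cat., acetone) should give 4-iodo-2-methylbut-3-yn-2-ol F4. cis-Reduction with diimide (2-nitrobenzenesulfonyl hydrazide, Et3N, THF–iPrOH, rt) should then give 7.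

**Further compounds**
F1 | step 4 | 1-[3-methyl-3-(trimethylsilyloxy)but-1-yn-1-yl]-1,2-benziodoxol-3(1H)-one | CC(C)(O[Si](C)(C)C)C#CI1OC(=O)c2ccccc21
F2 | step 4 | (6R)-3,5-dihydroxy-6-[3-methyl-3-(trimethylsilyloxy)but-1-yn-1-yl]-4,6-bis(3-methylbut-2-en-1-yl)-2-(2-methylpropanoyl)cyclohexa-2,4-dien-1-one | CC(C)=CCC1=C(O)[C@](C#CC(C)(C)O[Si](C)(C)C)(CC=C(C)C)C(=O)C(C(=O)C(C)C)=C1O
F3 | step 4 | (6R)-3,5-dihydroxy-6-[(1Z)-3-methyl-3-(trimethylsilyloxy)but-1-en-1-yl]-4,6-bis(3-methylbut-2-en-1-yl)-2-(2-methylpropanoyl)cyclohexa-2,4-dien-1-one | CC(C)=CCC1=C(O)[C@](/C=C\C(C)(C)O[Si](C)(C)C)(CC=C(C)C)C(=O)C(C(=O)C(C)C)=C1O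
F0 | step 2 | none | none
F4 | step 3 | 4-iodo-2-methylbut-3-yn-2-ol | CC(C)(O)C#CI
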